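The oxolane is numbered O1, C2 (H2), C3 (OAc, benzyl), C4 (CH2OH), C5 (aryl). The acetate on quaternary C3 is read as the Baeyer–Villiger product of an acetyl group; the resulting 3-acetyl-oxolane is the retron of a Prins–pinacol rearrangement. Its precursor is a 2-aryl-4-alkenyl-4-methyl-1,3-dioxolane, prepared as a mixture of all stereoisomers. A confined chiral Brønsted acid ionizes it; Prins closure forms C4–C5, the pinacol shift forms C2–C3 and unveils the acetyl group. Both stereocentres of the acetal are erased, so the mixture converges on one ketone with C3, C4 and C5 set. Oxidation with retention and hydrogenolysis finish the route.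

Key step: step 8

Remark: the sense of induction of the chiral acid in step 8 cannot be derived from a model; the route is written for the enantiomer of the acid that gives the (3S,4R,5S) series, and the first experiment shows which one that is.
Remark: compounds 3, 5 to 8 and 12 are racemic at the carbinol carbon (5 to 8 and 12 are also both acetal epimers); their SMILES carry no descriptor at these centres because step 8 destroys both.

Step 1
Reactants: 1 hydroxyacetone; 2 ethynylmagnesium bromide
Product: 3 rac-2-methylbut-3-yne-1,2-diol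
Conditions: 2 (2.5 equiv), THF, 0 °C to rt; aq. NH4Cl
Reagents that add atoms: none
Why: Grignard 1,2-addition of the acetylide to the ketone after deprotonation of the hydroxyl group; the carbinol centre is deliberately left racemic because step 8 erases it.

Step 2
Reactants: 3 rac-2-methylbut-3-yne-1,2-diol; 4 3,4-dimethoxybenzaldehyde
Product: 5 2-(3,4-dimethoxyphenyl)-4-ethynyl-4-methyl-1,3-dioxolane (both epimers)
Conditions: pyridinium p-toluenesulfonate (cat.), toluene, reflux, Dean–Stark
Reagents that add atoms: none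
Why: Acid-catalysed acetalization with azeotropic removal of water closes the dioxolane on the 1,2-diol; the acetal protects the diol through steps 3 to 7 and is the latent oxocarbenium ion of step 8, so its epimers need no separation.

Step 3
Reactants: 5 2-(3,4-dimethoxyphenyl)-4-ethynyl-4-methyl-1,3-dioxolane
Product: 6 3-[2-(3,4-dimethoxyphenyl)-4-methyl-1,3-dioxolan-4-yl]prop-2-yn-1-ol
Conditions: n-BuLi, THF, −78 °C; (CH2O)n, −78 °C to rt
Reagents that add atoms: paraformaldehyde (as formaldehyde), C=O
Why: Deprotonation of the terminal alkyne and addition of the lithium acetylide to formaldehyde (alkynylation of an aldehyde) should give the propargylic alcohol whose hydroxyl group directs step 4.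

Step 4
Reactants: 6 3-[2-(3,4-dimethoxyphenyl)-4-methyl-1,3-dioxolan-4-yl]prop-2-yn-1-ol
Product: 7 (Z)-3-[2-(3,4-dimethoxyphenyl)-4-methyl-1,3-dioxolan-4-yl]-3-iodoprop-2-en-1-ol
Conditions: NaAlH2(OCH2CH2OMe)2 (Red-Al), THF, 0 °C; then I2, −78 to 0 °C
Reagents that add atoms: iodine, [I][I]
Why: Hydroxyl-directed trans-hydroalumination places hydride on the alkyne carbon next to CH2O and aluminium on the distal carbon through a five-membered alkoxyaluminate, and iodinolysis of the C–Al bond with retention should give the Z-iodide with iodine (the site of the later benzyl group) cis to CH2OH.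

Step 5
Reactants: 7 (Z)-3-[2-(3,4-dimethoxyphenyl)-4-methyl-1,3-dioxolan-4-yl]-3-iodoprop-2-en-1-ol
Product: 8 4-[(Z)-3-(benzyloxy)-1-iodoprop-1-en-1-yl]-2-(3,4-dimethoxyphenyl)-4-methyl-1,3-dioxolane
Conditions: NaH, BnBr, Bu4NI (cat.), THF, 0 °C to rt
Reagents that add atoms: benzyl bromide, BrCc1ccccc1
Why: Williamson etherification of the primary alkoxide; the benzyl ether is inert to organozinc, acid and peracid and leaves together with the phenolic benzyl group in step 10.

Step 6
Reactants: 9 4-(benzyloxy)-3-methoxybenzyl alcohol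
Product: 10 4-(benzyloxy)-3-methoxybenzyl chloride
Conditions: SOCl2, CH2Cl2, 0 °C
Reagents that add atoms: thionyl chloride, O=S(Cl)Cl
Why: Chlorodehydroxylation of the electron-rich benzylic alcohol via its chlorosulfite (nucleophilic substitution at the benzylic carbon).

Step 7
Reactants: 10 4-(benzyloxy)-3-methoxybenzyl chloride; 8 4-[(Z)-3-(benzyloxy)-1-iodoprop-1-en-1-yl]-2-(3,4-dimethoxyphenyl)-4-methyl-1,3-dioxolane
Product: 12 4-{(E)-4-(benzyloxy)-1-[4-(benzyloxy)-3-methoxyphenyl]but-2-en-2-yl}-2-(3,4-dimethoxyphenyl)-4-methyl-1,3-dioxolane (all four stereoisomers), via benzylzinc chloride 11 (not isolated)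
Conditions: Zn, LiCl, THF, rt; then 8, Pd(PPh3)4 (5 mol%), THF, rt to 50 °C
Reagents that add atoms: none
Why: LiCl-assisted insertion of zinc into the benzylic C–Cl bond and Negishi cross-coupling (oxidative addition of the alkenyl iodide to zerovalent palladium, transmetalation, reductive elimination) replace iodine by benzyl with retention of the alkene geometry, giving the E-alkene with benzyl cis to CH2OBn.

Step 8
Reactants: 12 4-{(E)-4-(benzyloxy)-1-[4-(benzyloxy)-3-methoxyphenyl]but-2-en-2-yl}-2-(3,4-dimethoxyphenyl)-4-methyl-1,3-dioxolane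
Product: 15 1-[(3S,4R,5S)-3-[4-(benzyloxy)-3-methoxybenzyl]-4-[(benzyloxy)methyl]-5-(3,4-dimethoxyphenyl)oxolan-3-yl]ethan-1-one, via oxocarbenium ion 13 (not isolated), via oxan-4-yl cation 14 (not isolated)
Conditions: C2-symmetric imidodiphosphorimidate acid HN[P(=NSO2CF3)(O2C20H10Ar2)]2 with Ar = 3,5-(CF3)2C6H3 on both 1,1'-binaphthalene-2,2'-diolate units (5 mol%, using the enantiomer that gives 15), 5 Å molecular sieves, CH2Cl2/cyclohexane, −40 to −20 °C
Reagents that add atoms: none
Why: Proposed new method: the acid opens the dioxolane to the E-configured aryl oxocarbenium ion 13, the alkene carbon that bears CH2OBn attacks it in a chair-like Prins cyclization (C4–C5 bond) to give tertiary cation 14, and a pinacol 1,2-shift of the ring CH2 from the carbinol carbon to the cationic carbon (C2–C3 bond) contracts the ring, releases the acetyl group and returns the proton to the catalyst. The closest known reaction types are the Lewis- or Brønsted-acid-promoted Prins–pinacol rearrangement of 4-alkenyl-1,3-dioxolanes to 3-acyloxolanes and the asymmetric Prins cyclization of aryl oxocarbenium ions paired with chiral imidodiphosphorimidate anions; new is the chiral-acid-catalysed, enantioconvergent variant. The oxane forms by 6-endo-trig closure and the oxolane by ring contraction, so the C5–O1–C2 unit is delivered to one face of the alkene. C5 is set by the face of the oxocarbenium ion left open by the chiral anion, which is held by a hydrogen bond to the tertiary OH; C4 follows from the chair with aryl and CH2OBn both equatorial (4,5-trans); C3 follows from the E-alkene, whose cis-related benzyl and CH2OBn groups stay cis, which puts acetyl cis to the aryl group. The step needs catalyst control over the carbinol centre of 12 and a cation placed next to the hydroxyl-bearing carbon: the carbinol and acetal centres are both destroyed in the step, so all four stereoisomers of 12 can converge, and the benzyl group on the internal alkene carbon directs the attack so that the cation forms exactly where the pinacol shift quenches it.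

Step 9
Reactants: 15 1-[(3S,4R,5S)-3-[4-(benzyloxy)-3-methoxybenzyl]-4-[(benzyloxy)methyl]-5-(3,4-dimethoxyphenyl)oxolan-3-yl]ethan-1-one
Product: 16 (3S,4R,5S)-3-[4-(benzyloxy)-3-methoxybenzyl]-4-[(benzyloxy)methyl]-5-(3,4-dimethoxyphenyl)oxolan-3-yl acetate
Conditions: mCPBA, NaHCO3, CH2Cl2, 0 °C to rt
Reagents that add atoms: mCPBA (3-chloroperoxybenzoic acid), O=C(OO)c1cccc(Cl)c1
Why: Baeyer–Villiger oxidation: in the Criegee intermediate the tertiary C3 migrates in preference to methyl and with retention of configuration, so the acetyl group should become the tertiary acetate without change at C3.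

Step 10
Reactants: 16 (3S,4R,5S)-3-[4-(benzyloxy)-3-methoxybenzyl]-4-[(benzyloxy)methyl]-5-(3,4-dimethoxyphenyl)oxolan-3-yl acetate
Product: 17 (3S,4R,5S)-5-(3,4-dimethoxyphenyl)-3-(4-hydroxy-3-methoxybenzyl)-4-(hydroxymethyl)oxolan-3-yl acetate
Conditions: H2 (1 atm), Pd/C (10% palladium on carbon), EtOAc, rt, stopped at full conversion of 16
Reagents that add atoms: none
Why: Palladium-catalysed hydrogenolysis should cleave the aryl and the primary alkyl benzyl ether under neutral conditions, which avoids acetyl migration from the tertiary to the primary oxygen, and is stopped before the slower hydrogenolysis of the benzylic C5–O1 bond sets in.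

Compound list
1 | hydroxyacetone (1-hydroxypropan-2-one) | CC(=O)CO | starting material
2 | ethynylmagnesium bromide | C#C[Mg]Br | starting material
3 | rac-2-methylbut-3-yne-1,2-diol | C#CC(C)(O)CO | intermediate
4 | 3,4-dimethoxybenzaldehyde | COc1ccc(C=O)cc1OC | starting material
5 | 2-(3,4-dimethoxyphenyl)-4-ethynyl-4-methyl-1,3-dioxolane (racemic, both acetal epimers) | C#CC1(C)COC(c2ccc(OC)c(OC)c2)O1 | intermediate
6 | 3-[2-(3,4-dimethoxyphenyl)-4-methyl-1,3-dioxolan-4-yl]prop-2-yn-1-ol (racemic, both acetal epimers) | OCC#CC1(C)COC(c2ccc(OC)c(OC)c2)O1 | intermediate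
7 | (Z)-3-[2-(3,4-dimethoxyphenyl)-4-methyl-1,3-dioxolan-4-yl]-3-iodoprop-2-en-1-ol (racemic, both acetal epimers) | OC/C=C(\I)C1(C)COC(c2ccc(OC)c(OC)c2)O1 | intermediate
8 | 4-[(Z)-3-(benzyloxy)-1-iodoprop-1-en-1-yl]-2-(3,4-dimethoxyphenyl)-4-methyl-1,3-dioxolane (racemic, both acetal epimers) | I/C(=C\COCc1ccccc1)C1(C)COC(c2ccc(OC)c(OC)c2)O1 | intermediate
9 | 4-(benzyloxy)-3-methoxybenzyl alcohol | COc1cc(CO)ccc1OCc1ccccc1 | starting material
10 | 4-(benzyloxy)-3-methoxybenzyl chloride | COc1cc(CCl)ccc1OCc1ccccc1 | intermediate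
11 | [4-(benzyloxy)-3-methoxybenzyl]zinc chloride | COc1cc(C[Zn]Cl)ccc1OCc1ccccc1 | intermediate (not isolated)
12 | 4-{(E)-4-(benzyloxy)-1-[4-(benzyloxy)-3-methoxyphenyl]but-2-en-2-yl}-2-(3,4-dimethoxyphenyl)-4-methyl-1,3-dioxolane (racemic, both acetal epimers) | COc1ccc(C2OCC(C)(O2)/C(Cc2ccc(OCc3ccccc3)c(OC)c2)=C/COCc2ccccc2)cc1OC | intermediate
13 | [(3,4-dimethoxyphenyl)methylidene]{(E)-5-(benzyloxy)-3-[4-(benzyloxy)-3-methoxybenzyl]-2-hydroxy-2-methylpent-3-en-1-yl}oxonium, E at C=O, paired with the catalyst anion | COc1ccc(C=[O+]CC(C)(O)/C(Cc2ccc(OCc3ccccc3)c(OC)c2)=C/COCc2ccccc2)cc1OC | intermediate (not isolated)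
14 | (2S,3R)-3-[(benzyloxy)methyl]-4-[4-(benzyloxy)-3-methoxybenzyl]-2-(3,4-dimethoxyphenyl)-5-hydroxy-5-methyloxan-4-ylium, paired with the catalyst anion | COc1cc(C[C+]2C(C)(O)CO[C@H](c3ccc(OC)c(OC)c3)[C@H]2COCc2ccccc2)ccc1OCc1ccccc1 | intermediate (not isolated)
15 | 1-[(3S,4R,5S)-3-[4-(benzyloxy)-3-methoxybenzyl]-4-[(benzyloxy)methyl]-5-(3,4-dimethoxyphenyl)oxolan-3-yl]ethan-1-one | COc1cc(C[C@@]2(C(C)=O)CO[C@H](c3ccc(OC)c(OC)c3)[C@H]2COCc2ccccc2)ccc1OCc1ccccc1 | intermediate
16 | (3S,4R,5S)-3-[4-(benzyloxy)-3-methoxybenzyl]-4-[(benzyloxy)methyl]-5-(3,4-dimethoxyphenyl)oxolan-3-yl acetate | COc1cc(C[C@@]2(OC(C)=O)CO[C@H](c3ccc(OC)c(OC)c3)[C@H]2COCc2ccccc2)ccc1OCc1ccccc1 | intermediate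
17 | (3S,4R,5S)-5-(3,4-dimethoxyphenyl)-3-(4-hydroxy-3-methoxybenzyl)-4-(hydroxymethyl)oxolan-3-yl acetate | COc1cc(C[C@@]2(OC(C)=O)CO[C@H](c3ccc(OC)c(OC)c3)[C@H]2CO)ccc1O | target

Total step count: 10. Longest linear sequence: 9 steps (steps 1 to 5 and 7 to 10).

Steps most likely to fail

Step 8 (proposed new method). The catalyst may fail to override the carbinol centre, so that one enantiomer of 12 cyclizes through the wrong chair and lowers the enantiomeric purity. Proton loss or a hydride shift at cation 14 may also outrun the pinacol shift. The fallback uses known chemistry and sets out from acetal 12. The stoichiometric Lewis-acid Prins–pinacol rearrangement (SnCl4, CH2Cl2, −78 to −20 °C) should give the ketone with the same relative configuration as a racemate, that is 15 together with the mirror-image ketone F1. Preparative chromatography on a chiral stationary phase removes F1, and the route is re-entered at 15.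

Step 10. Hydrogenolytic opening of the benzylic C5–O1 bond of the electron-rich 5-aryl-oxolane may compete while the slowly cleaved primary alkyl benzyl ether is still present. The fallback changes the protecting group and sets out from iodo alcohol 7. Silylation (t-BuPh2SiCl, imidazole, DMF) should give silyl ether F2. Coupling with 11 under the conditions of step 7 should give acetal F3, and the conditions of step 8 should give ketone F4. Baeyer–Villiger oxidation as in step 9 should give acetate F5. HF·pyridine in THF removes the silyl group without base, hence without acetyl migration, and should give alcohol F6. A brief hydrogenolysis (H2, Pd/C, EtOAc) then cleaves only the fast-reacting aryl benzyl ether and returns to the route at 17.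

Step 4. The alkenylaluminate may eliminate the dioxolane oxygen to form an allene, or be protonated before iodination. The fallback sets out from propargylic alcohol 6. Trans-hydrosilylation with BnMe2SiH and [Cp*Ru(MeCN)3]PF6 (cat.) in CH2Cl2 places silicon on the alkyne carbon distal to the hydroxyl group and hydrogen trans to it, and should give alkenylsilane F7. Iododesilylation with retention (N-iodosuccinimide, 2,6-lutidine, (CF3)2CHOH, 0 °C) returns to the route at 7.

Further compounds
F1 | step 8 | 1-[(3R,4S,5R)-3-[4-(benzyloxy)-3-methoxybenzyl]-4-[(benzyloxy)methyl]-5-(3,4-dimethoxyphenyl)oxolan-3-yl]ethan-1-one | COc1cc(C[C@]2(C(C)=O)CO[C@@H](c3ccc(OC)c(OC)c3)[C@@H]2COCc2ccccc2)ccc1OCc1ccccc1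
F2 | step 10 | 4-[(Z)-3-{[tert-butyl(diphenyl)silyl]oxy}-1-iodoprop-1-en-1-yl]-2-(3,4-dimethoxyphenyl)-4-methyl-1,3-dioxolane | I/C(=C\CO[Si](c1ccccc1)(c1ccccc1)C(C)(C)C)C1(C)COC(c2ccc(OC)c(OC)c2)O1
F3 | step 10 | 4-{(E)-1-[4-(benzyloxy)-3-methoxyphenyl]-4-{[tert-butyl(diphenyl)silyl]oxy}but-2-en-2-yl}-2-(3,4-dimethoxyphenyl)-4-methyl-1,3-dioxolane | COc1ccc(C2OCC(C)(O2)/C(Cc2ccc(OCc3ccccc3)c(OC)c2)=C/CO[Si](c2ccccc2)(c2ccccc2)C(C)(C)C)cc1OC
F4 | step 10 | 1-[(3S,4R,5S)-3-[4-(benzyloxy)-3-methoxybenzyl]-4-({[tert-butyl(diphenyl)silyl]oxy}methyl)-5-(3,4-dimethoxyphenyl)oxolan-3-yl]ethan-1-one | COc1cc(C[C@@]2(C(C)=O)CO[C@H](c3ccc(OC)c(OC)c3)[C@H]2CO[Si](c2ccccc2)(c2ccccc2)C(C)(C)C)ccc1OCc1ccccc1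
F5 | step 10 | (3S,4R,5S)-3-[4-(benzyloxy)-3-methoxybenzyl]-4-({[tert-butyl(diphenyl)silyl]oxy}methyl)-5-(3,4-dimethoxyphenyl)oxolan-3-yl acetate | COc1cc(C[C@@]2(OC(C)=O)CO[C@H](c3ccc(OC)c(OC)c3)[C@H]2CO[Si](c2ccccc2)(c2ccccc2)C(C)(C)C)ccc1OCc1ccccc1
F6 | step 10 | (3S,4R,5S)-3-[4-(benzyloxy)-3-methoxybenzyl]-5-(3,4-dimethoxyphenyl)-4-(hydroxymethyl)oxolan-3-yl acetate | COc1cc(C[C@@]2(OC(C)=O)CO[C@H](c3ccc(OC)c(OC)c3)[C@H]2CO)ccc1OCc1ccccc1
F7 | step 4 | (Z)-3-[benzyl(dimethyl)silyl]-3-[2-(3,4-dimethoxyphenyl)-4-methyl-1,3-dioxolan-4-yl]prop-2-en-1-ol | OC/C=C(\[Si](C)(C)Cc1ccccc1)C1(C)COC(c2ccc(OC)c(OC)c2)O1
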